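**Strategy.** Everything rests on the C1–C2 bond, the edge shared by the 14-membered carbocycle and the cis-fused α-methylene-γ-butyrolactone (cembrane numbering: C1 carries the acrylate carbon C15, C2 the lactone oxygen and the C3=C4 alkene). C2 is therefore a latent enal carbon and C1 the γ-carbon of a 2-(methoxycarbonyl)allyl metal. One chromium-catalysed, ligand-controlled intramolecular allylation closes the macrocycle, sets C1 and C2 syn and, after lactonisation, delivers the lactone with its exocyclic methylene. Its precursor is an achiral, open-chain C20 tetraene (an oxidised geranylgeranial) with an (E)-enal at one end and a (Z)-2-(bromomethyl)enoate at the other, built linearly from geraniol by two Claisen rearrangements.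

Key step: step 13

Numbering: cembrane numbering throughout: C1 (ring CH bearing C15), C2 (ring CH–O), C3=C4 (C18 methyl), C7=C8 (C19, the CH2OAc carbon), C11=C12 (C20 methyl), C15(=C16H2)–C17(=O).

Assumption: ligand L, C2-symmetric 1,8-bis(4-isopropyl-4,5-dihydrooxazol-2-yl)-3,6-diphenyl-9H-carbazole, is taken as whichever enantiomer delivers the allyl group to the aldehyde face that gives (1S,2S); a model allylation of a simple enal is used to check the sense.

Step 1
Reactants: 1 geraniol
Product: 2 geranyl tert-butyldimethylsilyl ether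
Conditions: TBSCl, imidazole, DMF, 0 °C to rt
Reagents that add atoms: tert-butyldimethylsilyl chloride, CC(C)(C)[Si](C)(C)Cl
Why: Standard silyl ether formation on a primary allylic alcohol masks the C2 oxygen until the enal is needed; no stereocentre is formed.

Step 2
Reactants: 2 geranyl tert-butyldimethylsilyl ether
Product: 3 racemic terminal epoxide of 2
Conditions: mCPBA (1.0 equiv), CH2Cl2, −20 to 0 °C
Reagents that add atoms: 3-chloroperbenzoic acid, OOC(=O)c1cccc(Cl)c1
Why: Prilezhaev epoxidation should take the distal trisubstituted alkene, the C3=C4 alkene being deactivated by the allylic silyloxy group; the new stereocentre is racemic and is excised in step 3.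

Step 3
Reactants: 3 racemic terminal epoxide
Product: 5 (4E)-6-(tert-butyldimethylsilyloxy)-4-methylhex-4-enal, via diol 4 (not isolated)
Conditions: H5IO6 (1.2 equiv), THF/Et2O, 0 °C
Reagents that add atoms: none
Why: Periodic acid should hydrolyse the epoxide to diol 4 and cleave it (glycol cleavage of the Malaprade type) to the C7 aldehyde and acetone, which removes the stereocentre.

Step 4
Reactants: 5 (4E)-6-(tert-butyldimethylsilyloxy)-4-methylhex-4-enal
Product: 6 racemic (6E)-8-(tert-butyldimethylsilyloxy)-6-methyl-2-methylideneoct-6-ene-1,3-diol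
Conditions: 2-bromoprop-2-en-1-ol (1.5 equiv), t-BuLi (4.5 equiv), Et2O, −78 to 0 °C; then 5, −78 °C; aq. NH4Cl
Reagents that add atoms: 2-bromoprop-2-en-1-ol, C=C(Br)CO
Why: Bromine–lithium exchange on the lithium alkoxide gives an O,2-dilithiated allyl alcohol whose alkenyllithium adds 1,2 to the aldehyde (organolithium addition), bringing in C8, C9 and C19 with its oxygen; the C7 carbinol is racemic and becomes sp2 in step 6.

Step 5
Reactants: 6 racemic 2-methylidene-1,3-diol
Product: 7 racemic (6E)-8-(tert-butyldimethylsilyloxy)-3-hydroxy-6-methyl-2-methylideneoct-6-en-1-yl acetate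
Conditions: AcCl (1.05 equiv), 2,4,6-collidine, CH2Cl2, −78 °C
Reagents that add atoms: acetyl chloride, CC(=O)Cl
Why: Kinetically controlled acylation with AcCl and a hindered pyridine base should acetylate the primary in preference to the secondary allylic hydroxyl, which installs the C19 acetate of the target and blocks that oxygen from vinylation.

Step 6
Reactants: 7 racemic hydroxy acetate
Product: 9 (2Z,6E)-8-(tert-butyldimethylsilyloxy)-6-methyl-2-(3-oxopropyl)octa-2,6-dien-1-yl acetate, via allyl vinyl ether 8 (not isolated)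
Conditions: ethyl vinyl ether (solvent), Hg(OAc)2 (0.2 equiv), reflux; concentrate; then PhMe, 110 °C (sealed tube)
Reagents that add atoms: ethyl vinyl ether, C=COCC
Why: Hg(OAc)2-catalysed transvinylation gives allyl vinyl ether 8, whose Claisen rearrangement ([3,3]-sigmatropic) through a chair with the C6 chain pseudo-equatorial forms the C9–C10 bond and the C7=C8 alkene with C6 trans to C9 (cis to CH2OAc) and leaves C11 as an aldehyde.

Step 7
Reactants: 9 (2Z,6E)-aldehyde
Product: 10 racemic (2Z,6E)-8-(tert-butyldimethylsilyloxy)-2-(3-hydroxy-4-methylpent-4-en-1-yl)-6-methylocta-2,6-dien-1-yl acetate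
Conditions: isopropenylmagnesium bromide (1.1 equiv), THF, −78 °C; aq. NH4Cl
Reagents that add atoms: isopropenylmagnesium bromide, C=C(C)[Mg]Br
Why: Grignard addition at low temperature should take the aldehyde in preference to the acetate; the C11 carbinol is racemic and becomes sp2 in step 8.

Step 8
Reactants: 10 racemic isopropenyl carbinol
Product: 12 (2Z,6E)-8-(tert-butyldimethylsilyloxy)-6-methyl-2-[(3E)-4-methyl-7-oxohept-3-en-1-yl]octa-2,6-dien-1-yl acetate, via allyl vinyl ether 11 (not isolated)
Conditions: ethyl vinyl ether (solvent), Hg(OAc)2 (0.2 equiv), reflux; concentrate; then PhMe, 110 °C (sealed tube)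
Reagents that add atoms: ethyl vinyl ether, C=COCC
Why: Second transvinylation and Claisen rearrangement: the chair with the C10 chain pseudo-equatorial forms the C13–C14 bond and the (E)-C11=C12 alkene and ends in the C1 aldehyde.

Step 9
Reactants: 12 C1 aldehyde
Product: 13 methyl rac-(6E,10Z,14E)-10-(acetoxymethyl)-16-(tert-butyldimethylsilyloxy)-3-hydroxy-6,14-dimethyl-2-methylidenehexadeca-6,10,14-trienoate
Conditions: methyl acrylate (10 equiv, neat), DABCO (1.0 equiv), rt
Reagents that add atoms: methyl acrylate, C=CC(=O)OC
Why: Morita–Baylis–Hillman reaction of the unhindered aliphatic aldehyde adds C15, C16 and C17; the C1 carbinol is racemic and becomes sp2 in step 10.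

Step 10
Reactants: 13 Morita–Baylis–Hillman alcohol
Product: 14 methyl (2Z,6E,10Z,14E)-10-(acetoxymethyl)-2-(bromomethyl)-16-(tert-butyldimethylsilyloxy)-6,14-dimethylhexadeca-2,6,10,14-tetraenoate
Conditions: NBS (1.5 equiv), Me2S (1.8 equiv), CH2Cl2, 0 °C to rt
Reagents that add atoms: N-bromosuccinimide, O=C1CCC(=O)N1Br
Why: The bromodimethylsulfonium reagent (Corey–Kim type) activates the hydroxyl and bromide attacks C16 in an SN2' sense, the allylic transposition giving the thermodynamically preferred Z bromide in which C14 is trans to the ester, the geometry the key step needs for the cis lactone.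

Step 11
Reactants: 14 silyl ether bromide
Product: 15 methyl (2Z,6E,10Z,14E)-10-(acetoxymethyl)-2-(bromomethyl)-16-hydroxy-6,14-dimethylhexadeca-2,6,10,14-tetraenoate
Conditions: aq. HF (48 %), MeCN, 0 °C
Reagents that add atoms: none
Why: Acidic fluoride cleaves the primary silyl ether (desilylation) under non-basic, weakly nucleophilic conditions that should spare the allylic bromide, the acetate and the enoate.

Step 12
Reactants: 15 allylic alcohol
Product: 16 methyl (2Z,6E,10Z,14E)-10-(acetoxymethyl)-2-(bromomethyl)-6,14-dimethyl-16-oxohexadeca-2,6,10,14-tetraenoate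
Conditions: Dess–Martin periodinane, CH2Cl2, 0 °C to rt
Reagents that add atoms: none
Why: Dess–Martin oxidation converts the primary allylic alcohol into the (E)-enal without touching the allylic bromide or isomerising the C3=C4 alkene.

Step 13
Reactants: 16 bromo enal
Product: 19 target cis-fused cembranolide (1S,2S), via silyl ether 17 (not isolated), via hydroxy ester 18 (not isolated)
Conditions: CrCl2 (20 mol %), ligand L (22 mol %, the enantiomer that gives (1S,2S)-17), i-Pr2NEt (40 mol %), Mn powder (3 equiv), Me3SiCl (2 equiv), THF, rt, 16 added by syringe pump (final 2 mM); then aq. HCl (1 M), THF, rt; then TsOH·H2O (10 mol %), CH2Cl2, rt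
Reagents that add atoms: none
Why: CrCl2, regenerated by Mn, reduces the allylic C16–Br bond to a ligand-bound allylchromium (trivalent chromium) that keeps the Z geometry and adds through its γ-carbon C1 to the C2 aldehyde in a closed six-membered chair transition state, Me3SiCl then releasing the alkoxide as silyl ether 17 so that chromium turns over. The closest known reactions are the chromium-catalysed enantioselective 2-(alkoxycarbonyl)allylation of aldehydes with bis(oxazolinyl)carbazole ligands (a Nozaki–Hiyama–Kishi-type allylation) and the CrCl2-mediated macrocyclising allylations used for cembranoids. The 14-membered carbocycle closes by γ-attack of the allyl unit (SE2') in a 1,2-addition to the carbonyl, which leaves C15=C16 exocyclic, and the lactone then closes by 5-exo-trig acyl substitution of the C2 hydroxyl on the methyl ester. The relative configuration follows from the chair, in which C3 is equatorial and C14 axial (Z-allyl), giving the syn adduct and hence the cis-fused lactone; the absolute configuration at C2, and with it at C1, is set by the ligand, which shields one face of the aldehyde. The step needs γ- over α-attack and 1,2- over 1,4-addition (both inherent to allylchromium reagents), ring closure over oligomerisation (slow addition at high dilution) and tolerance of the allylic acetate and the enoate (neither should be reduced by CrCl2 or Mn).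

**Compound list**

1 | geraniol, (2E)-3,7-dimethylocta-2,6-dien-1-ol | CC(C)=CCC/C(C)=C/CO | starting material
2 | geranyl tert-butyldimethylsilyl ether | CC(C)=CCC/C(C)=C/CO[Si](C)(C)C(C)(C)C | intermediate
3 | racemic 6,7-epoxygeranyl tert-butyldimethylsilyl ether | CC1(C)OC1CC/C(C)=C/CO[Si](C)(C)C(C)(C)C | intermediate
4 | racemic 6,7-dihydroxy-6,7-dihydrogeranyl tert-butyldimethylsilyl ether | CC(C)(O)C(O)CC/C(C)=C/CO[Si](C)(C)C(C)(C)C | intermediate (not isolated)
5 | (4E)-6-(tert-butyldimethylsilyloxy)-4-methylhex-4-enal | O=CCC/C(C)=C/CO[Si](C)(C)C(C)(C)C | intermediate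
6 | racemic (6E)-8-(tert-butyldimethylsilyloxy)-6-methyl-2-methylideneoct-6-ene-1,3-diol | C=C(CO)C(O)CC/C(C)=C/CO[Si](C)(C)C(C)(C)C | intermediate
7 | racemic (6E)-8-(tert-butyldimethylsilyloxy)-3-hydroxy-6-methyl-2-methylideneoct-6-en-1-yl acetate | CC(=O)OCC(=C)C(O)CC/C(C)=C/CO[Si](C)(C)C(C)(C)C | intermediate
8 | racemic (6E)-8-(tert-butyldimethylsilyloxy)-3-(ethenyloxy)-6-methyl-2-methylideneoct-6-en-1-yl acetate | CC(=O)OCC(=C)C(OC=C)CC/C(C)=C/CO[Si](C)(C)C(C)(C)C | intermediate (not isolated)
9 | (2Z,6E)-8-(tert-butyldimethylsilyloxy)-6-methyl-2-(3-oxopropyl)octa-2,6-dien-1-yl acetate | O=CCC/C(COC(C)=O)=C/CC/C(C)=C/CO[Si](C)(C)C(C)(C)C | intermediate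
10 | racemic (2Z,6E)-8-(tert-butyldimethylsilyloxy)-2-(3-hydroxy-4-methylpent-4-en-1-yl)-6-methylocta-2,6-dien-1-yl acetate | C=C(C)C(O)CC/C(COC(C)=O)=C/CC/C(C)=C/CO[Si](C)(C)C(C)(C)C | intermediate
11 | racemic (2Z,6E)-8-(tert-butyldimethylsilyloxy)-2-[3-(ethenyloxy)-4-methylpent-4-en-1-yl]-6-methylocta-2,6-dien-1-yl acetate | C=C(C)C(OC=C)CC/C(COC(C)=O)=C/CC/C(C)=C/CO[Si](C)(C)C(C)(C)C | intermediate (not isolated)
12 | (2Z,6E)-8-(tert-butyldimethylsilyloxy)-6-methyl-2-[(3E)-4-methyl-7-oxohept-3-en-1-yl]octa-2,6-dien-1-yl acetate | O=CCC/C(C)=C/CC/C(COC(C)=O)=C/CC/C(C)=C/CO[Si](C)(C)C(C)(C)C | intermediate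
13 | methyl rac-(6E,10Z,14E)-10-(acetoxymethyl)-16-(tert-butyldimethylsilyloxy)-3-hydroxy-6,14-dimethyl-2-methylidenehexadeca-6,10,14-trienoate | C=C(C(=O)OC)C(O)CC/C(C)=C/CC/C(COC(C)=O)=C/CC/C(C)=C/CO[Si](C)(C)C(C)(C)C | intermediate
14 | methyl (2Z,6E,10Z,14E)-10-(acetoxymethyl)-2-(bromomethyl)-16-(tert-butyldimethylsilyloxy)-6,14-dimethylhexadeca-2,6,10,14-tetraenoate | COC(=O)/C(CBr)=C/CC/C(C)=C/CC/C(COC(C)=O)=C/CC/C(C)=C/CO[Si](C)(C)C(C)(C)C | intermediate
15 | methyl (2Z,6E,10Z,14E)-10-(acetoxymethyl)-2-(bromomethyl)-16-hydroxy-6,14-dimethylhexadeca-2,6,10,14-tetraenoate | COC(=O)/C(CBr)=C/CC/C(C)=C/CC/C(COC(C)=O)=C/CC/C(C)=C/CO | intermediate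
16 | methyl (2Z,6E,10Z,14E)-10-(acetoxymethyl)-2-(bromomethyl)-6,14-dimethyl-16-oxohexadeca-2,6,10,14-tetraenoate | COC(=O)/C(CBr)=C/CC/C(C)=C/CC/C(COC(C)=O)=C/CC/C(C)=C/C=O | intermediate
17 | methyl 2-[(1S,2S,3E,7Z,11E)-8-(acetoxymethyl)-4,12-dimethyl-2-(trimethylsilyloxy)cyclotetradeca-3,7,11-trien-1-yl]prop-2-enoate | COC(=O)C(=C)[C@@H]1CC/C(C)=C/CC/C(COC(C)=O)=C/CC/C(C)=C/[C@@H]1O[Si](C)(C)C | intermediate (not isolated)
18 | methyl 2-[(1S,2S,3E,7Z,11E)-8-(acetoxymethyl)-2-hydroxy-4,12-dimethylcyclotetradeca-3,7,11-trien-1-yl]prop-2-enoate | COC(=O)C(=C)[C@@H]1CC/C(C)=C/CC/C(COC(C)=O)=C/CC/C(C)=C/[C@@H]1O | intermediate (not isolated)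
19 | [(3aS,6E,10Z,14E,15aS)-6,14-dimethyl-3-methylidene-2-oxo-2,3,3a,4,5,8,9,12,13,15a-decahydrocyclotetradeca[b]furan-10-yl]methyl acetate (cis-fused lactone; 1S,2S in cembrane numbering) | C=C1C(=O)O[C@H]2/C=C(\C)CC/C=C(\COC(C)=O)CC/C=C(\C)CC[C@@H]12 | target

**Step count and risks**

Total step count: 13. Longest linear sequence: 13 steps (geraniol 1 to target 19; the route is fully linear).

Steps most likely to fail:

1. Step 13. The ligand may discriminate the aldehyde faces too weakly in the macrocyclic chair transition state, or chromium turnover at high dilution may be slow enough for oligomerisation to compete. Fallback, from 16: the ligand is left out and CrCl2 is used in excess (THF, slow addition, high dilution), so that only the Z-allyl geometry and the chair transition state are relied on. This should give the cis hydroxy ester as a racemate, that is 18 together with the mirror-image hydroxy ester F1. Brief acid treatment (TsOH, CH2Cl2) should lactonise both to 19 and the enantiomeric lactone F2. Preparative chromatography on a chiral stationary phase (cellulose tris(3,5-dimethylphenylcarbamate)) then returns the route to 19.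

2. Step 6 (step 8 carries the same risk). Transvinylation may stop short of completion, and part of the rearrangement may pass through the chair with the C6 chain axial, which erodes the C7=C8 geometry. Fallback, from 7: heating with N,N-dimethylacetamide dimethyl acetal (xylene, 140 °C) should give the ketene N,O-acetal F3 (not isolated). Its Eschenmoser–Claisen rearrangement, in which the dimethylamino group penalises the axial C6 chain by 1,3-diaxial repulsion, gives the dimethylamide F4. Cp2Zr(H)Cl (THF, rt) then reduces the tertiary amide, and not the acetate, to the aldehyde, returning the route to 9.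

3. Step 9. Addition of the acrylate–amine adduct to an enolisable aliphatic aldehyde is slow, so aldol self-condensation and acrylate oligomerisation can overtake it. Fallback, from 12: methyl propiolate is hydroaluminated with i-Bu2AlH in the presence of N-methylmorpholine N-oxide (THF, 0 °C) to the α-(methoxycarbonyl)vinylalane F5. This should add to the aldehyde of 12 at 0 °C and, after aqueous work-up, return the route to 13.

Further compounds
F1 | step 13 | mirror-image hydroxy ester, methyl 2-[(1R,2R,3E,7Z,11E)-8-(acetoxymethyl)-2-hydroxy-4,12-dimethylcyclotetradeca-3,7,11-trien-1-yl]prop-2-enoate | COC(=O)C(=C)[C@H]1CC/C(C)=C/CC/C(COC(C)=O)=C/CC/C(C)=C/[C@H]1O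
F2 | step 13 | enantiomeric lactone, (3aR,15aR) enantiomer of 19 | C=C1C(=O)O[C@@H]2/C=C(\C)CC/C=C(\COC(C)=O)CC/C=C(\C)CC[C@H]12
F3 | step 6 | ketene N,O-acetal, racemic (6E)-8-(tert-butyldimethylsilyloxy)-3-{[1-(dimethylamino)ethenyl]oxy}-6-methyl-2-methylideneoct-6-en-1-yl acetate | CC(=O)OCC(=C)C(OC(=C)N(C)C)CC/C(C)=C/CO[Si](C)(C)C(C)(C)C
F4 | step 6 | dimethylamide, (4Z,8E)-4-(acetoxymethyl)-10-(tert-butyldimethylsilyloxy)-N,N,8-trimethyldeca-4,8-dienamide | CN(C)C(=O)CC/C(COC(C)=O)=C/CC/C(C)=C/CO[Si](C)(C)C(C)(C)C
F5 | step 9 | α-(methoxycarbonyl)vinylalane, methyl 2-(diisobutylalumanyl)prop-2-enoate | COC(=O)C(=C)[Al](CC(C)C)CC(C)C
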